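**Retrosynthetic overview**
1. Feature: in ring C (C5–C6–C7–C8–C9–C10, closed through the cyclobutane ring A, C4–C5–C11–C10) the oxygen-bearing C7 and C9 are separated only by C8 and flanked by the quaternary C6 and C10, so without C8 ring C is a six-membered acyloin ring (C1 = ketone carbon; ring B = C1–C2–C3–C4 and C11; "upper" = the face of ring A that carries the C1–C3 bridge).
2. Target ⇐ double angeloylation and C1 oxidation of the (7R,9R)-diol ⇐ reagent-controlled, then hydroxyl-directed, reduction of the 7,9-dione.
3. 7,9-Dione ⇐ insertion of C8 (from CH2I2) between C7 and C9 of the enediol bis(trimethylsilyl ether): cyclopropanation, then FeCl3 cleavage of C7–C9.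
4. Enediol ether ⇐ acyloin condensation of the C7/C9 diester ⇐ lactone made by a Reformatsky addition of the C6 unit, tethered through O–C9, to the C5 ketone (fixes C5), then radical deoxygenation.
5. C5 ketone (rings A and B at once) ⇐ intramolecular ketene–alkene [2+2] of a citronellic-type acid built from methyl hydrogen (R)-3-methylglutarate (C3) and an E-alkenyl iodide from propargyl alcohol (C10); ring order: A+B, temporary lactone, six-membered ring C, seven-membered ring C.

Key step: step 18

Remark: methyl hydrogen (R)-3-methylglutarate (5) is taken as a commercial compound; it is also the product of pig-liver-esterase hydrolysis of dimethyl 3-methylglutarate.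
Remark: in step 19 the C9 carbonyl, which has no gem-dimethyl neighbour, is taken to be reduced first; reduction at C7 by the same reagent would lead to the same diol 31.

**Route**

Step 1
Reactants: 1 propargyl alcohol
Product: 3 (E)-3-iodo-2-methylprop-2-en-1-ol, via alkenylalane 2 (not isolated)
Conditions: Me3Al (3 equiv), Cp2ZrCl2 (0.25 equiv), CH2Cl2, 0 °C → rt; then I2, THF, −30 → 0 °C; aq. K2CO3
Reagents that add atoms: trimethylaluminium, C[Al](C)C; iodine, II
Why: Negishi zirconium-catalysed carboalumination adds CH3 and Al syn across the alkyne with CH3 on the internal carbon, and iodinolysis of the C–Al bond with retention gives the E-iodide (I cis to CH3), the geometry that later puts the C10 methyl on the upper face.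

Step 2
Reactants: 3 (E)-3-iodo-2-methylprop-2-en-1-ol
Product: 4 (E)-1-iodo-3-[(4-methoxybenzyl)oxy]-2-methylprop-1-ene
Conditions: NaH, 4-methoxybenzyl chloride, Bu4NI (cat.), THF/DMF, 0 °C → rt
Reagents that add atoms: 4-methoxybenzyl chloride, COc1ccc(CCl)cc1
Why: Williamson etherification of the primary alkoxide; the iodoalkene has no β-hydrogen that could be eliminated.

Step 3
Reactants: 5 methyl hydrogen (R)-3-methylglutarate; 4 PMB-protected E-iodide
Product: 9 methyl (3R,6E)-8-[(4-methoxybenzyl)oxy]-3,7-dimethyl-5-oxooct-6-enoate, via acid chloride 6 (not isolated), via alkenyllithium 7 (not isolated), via alkenylzinc chloride 8 (not isolated)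
Conditions: 5, (COCl)2, DMF (cat.), CH2Cl2, 0 °C → rt, evaporate; 4, t-BuLi (2 equiv), Et2O, −78 °C, then ZnCl2, THF, −78 → 0 °C; then 6, Pd(PPh3)4 (5 mol %), THF, 0 °C → rt
Reagents that add atoms: none
Why: Negishi acylation: iodine–lithium exchange and transmetalation to zinc keep the alkene geometry, and the zerovalent palladium catalyst couples the alkenylzinc with the acid chloride only, leaving the methyl ester untouched.

Step 4
Reactants: 9 enone
Product: 10 methyl (3R,5S,6E)-5-hydroxy-8-[(4-methoxybenzyl)oxy]-3,7-dimethyloct-6-enoate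
Conditions: (R)-2-methyl-CBS-oxazaborolidine [(R)-1-methyl-3,3-diphenyl-tetrahydro-1H,3H-pyrrolo[1,2-c][1,3,2]oxazaborole] (0.2 equiv), catecholborane (1.5 equiv), toluene, −78 °C; crude product silylated at once
Reagents that add atoms: none
Why: Corey–Bakshi–Shibata reduction in which the alkenyl group is the large substituent, so the (R)-catalyst gives the (S)-carbinol; this sets C1, a temporary stereocentre that steers step 7.

Step 5
Reactants: 10 allylic alcohol
Product: 11 methyl (3R,5S,6E)-5-[(tert-butyldimethylsilyl)oxy]-8-[(4-methoxybenzyl)oxy]-3,7-dimethyloct-6-enoate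
Conditions: t-BuMe2SiOTf, 2,6-lutidine, CH2Cl2, −78 °C
Reagents that add atoms: tert-butyldimethylsilyl triflate, CC(C)(C)[Si](C)(C)OS(=O)(=O)C(F)(F)F
Why: Fast silylation of the secondary alcohol at low temperature forestalls δ-lactonisation onto the methyl ester.

Step 6
Reactants: 11 silyl ether ester
Product: 12 (3R,5S,6E)-5-[(tert-butyldimethylsilyl)oxy]-8-[(4-methoxybenzyl)oxy]-3,7-dimethyloct-6-enoic acid
Conditions: LiOH, THF/MeOH/H2O, rt; 1 M HCl to pH 4, 0 °C
Reagents that add atoms: lithium hydroxide, [Li+].[OH-]
Why: Saponification of the unhindered methyl ester; the silyl and benzyl ethers are stable to hydroxide.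

Step 7
Reactants: 12 acid
Product: 15 bicyclic C5 ketone, via acid chloride 13 (not isolated), via ketene 14 (not isolated)
Conditions: 1-chloro-N,N,2-trimethylprop-1-en-1-amine (1.2 equiv), CH2Cl2, 0 °C → rt; then syringe-pump addition (8 h) to Et3N (5 equiv), toluene, 110 °C (final 0.005 M)
Reagents that add atoms: none
Why: Intramolecular ketene–alkene [2+2] cycloaddition of the crossed type (carbonyl carbon C5 to the less substituted C11, ketene carbon C4 to C10) gives the bicyclo[3.1.1]heptan-6-one; addition is suprafacial on the alkene, so the E geometry puts the C10 methyl on the upper face, and the alkene face is chosen by allylic 1,3-strain (C1–H turns toward the C10 methyl, the silyloxy group outward) reinforced by the C3 methyl taking the equatorial position on the C5 side, which sets C4, C11 and C10.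

Step 8
Reactants: 15 bicyclic C5 ketone
Product: 16 C9 alcohol
Conditions: DDQ, CH2Cl2/pH 7 buffer, 0 °C
Reagents that add atoms: none
Why: Oxidative cleavage of the 4-methoxybenzyl ether; the silyl ether and the non-enolisable cyclobutanone are inert to DDQ.

Step 9
Reactants: 16 C9 alcohol; 17 2-bromo-2-methylpropanoyl bromide
Product: 18 C9 2-bromoisobutyrate
Conditions: pyridine, CH2Cl2, 0 °C
Reagents that add atoms: none
Why: Acylation of the primary alcohol by the acyl bromide (any internal hemiketal with the C5 ketone is in equilibrium with the open form and is drained by it); this attaches C6, C7 and both C6 methyls to the lower face of C10.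

Step 10
Reactants: 18 C9 2-bromoisobutyrate
Product: 19 C5-hydroxy lactone
Conditions: SmI2 (2.5 equiv), THF, −78 → −20 °C
Reagents that add atoms: none
Why: Samarium diiodide (divalent samarium) reduces the α-bromo ester to a samarium enolate that adds to the non-enolisable C5 ketone in an intramolecular Reformatsky reaction; the enolate carbon C6 is tied through O–C9 to the lower face of C10 and can reach only the lower face of C5, which sets C5 with C6 down and OH up.

Step 11
Reactants: 19 C5-hydroxy lactone
Product: 20 C5 methyl oxalate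
Conditions: methyl chlorooxoacetate, pyridine, DMAP (cat.), CH2Cl2, 0 °C → rt
Reagents that add atoms: methyl chlorooxoacetate, COC(=O)C(=O)Cl
Why: The small, very reactive oxalyl chloride acylates the tertiary alcohol under conditions too weakly basic for retro-aldol cleavage.

Step 12
Reactants: 20 C5 methyl oxalate
Product: 21 tricyclic lactone
Conditions: Bu3SnH (2 equiv), AIBN (0.2 equiv), toluene, 110 °C
Reagents that add atoms: none
Why: Barton-type radical deoxygenation of a tertiary methyl oxalate: the tin radical adds to the oxalate, C5–O scission gives the tertiary C5 radical, and because the lactone bridge holds C6 on the lower face, hydrogen is transferred to the upper face only, giving the C5 configuration of the target.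

Step 13
Reactants: 21 tricyclic lactone
Product: 22 C7/C9 diol
Conditions: LiAlH4, THF, 0 °C → rt
Reagents that add atoms: none
Why: Hydride reduction of the lactone opens the temporary ring to the two neopentyl alcohols; the silyl ether is stable.

Step 14
Reactants: 22 C7/C9 diol
Product: 23 C7/C9 dialdehyde
Conditions: (COCl)2, DMSO, CH2Cl2, −78 °C; Et3N, −78 → −20 °C
Reagents that add atoms: none
Why: Swern oxidation activates both alcohols as alkoxysulfonium ions before any aldehyde exists, so no lactol forms and no lactone 21 is regenerated; neither aldehyde can enolise.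

Step 15
Reactants: 23 C7/C9 dialdehyde
Product: 24 C7/C9 diacid
Conditions: NaClO2, NaH2PO4, 2-methylbut-2-ene, t-BuOH/H2O, rt
Reagents that add atoms: sodium chlorite, [Na+].[O-]Cl=O
Why: Pinnick oxidation converts hindered aldehydes into acids under buffered conditions that leave the silyl ether intact.

Step 16
Reactants: 24 C7/C9 diacid
Product: 25 C7/C9 dimethyl ester
Conditions: MeI, K2CO3, DMF, rt
Reagents that add atoms: iodomethane, CI
Why: O-Alkylation of the carboxylates is an SN2 reaction at the methyl carbon and is not slowed by the quaternary α-carbons.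

Step 17
Reactants: 25 C7/C9 dimethyl ester
Product: 26 C7=C9 enediol bis(trimethylsilyl ether)
Conditions: Na (4.4 equiv, dispersion), Me3SiCl (6 equiv), toluene, 110 °C; filtered under argon, used crude
Reagents that add atoms: chlorotrimethylsilane, C[Si](C)(C)Cl
Why: Rühlmann acyloin condensation: sodium reduces both non-enolisable esters to ketyls that couple across the 1,3-diaxial positions of ring A to the six-membered ring, and Me3SiCl traps the enediolate and removes methoxide.

Step 18
Reactants: 26 C7=C9 enediol bis(trimethylsilyl ether); 27 diiodomethane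
Product: 29 7,9-dione (C1 OTBS), via bis(silyloxy)cyclopropane 28 (not isolated)
Conditions: Et2Zn (4 equiv), CH2I2 (4 equiv), toluene, 0 °C → rt; aq. NH4Cl/pyridine work-up; then FeCl3 (2.5 equiv), DMF, 0 °C → rt; pH 7 work-up
Reagents that add atoms: none
Why: The zinc carbenoid EtZnCH2I, formed from Et2Zn and 27, transfers CH2 in a concerted [2+1] addition to the C7=C9 bond of 26, forming C7–C8 and C8–C9 at once and giving the 1,2-bis(silyloxy)bicyclo[4.1.0] unit of 28. FeCl3 (trivalent iron) then removes one electron from a silyloxy oxygen, the radical cation collapses by β-scission of the zero-atom bridge C7–C9 to a C7 carbonyl and a C9 α-silyloxy radical, and a second FeCl3 oxidises that radical to the C9 carbonyl with loss of Me3SiCl. The closest known reaction type is the Simmons–Smith cyclopropanation of acyloin-derived 1,2-bis(trimethylsilyloxy)cycloalkenes followed by FeCl3 ring opening to the homologous cycloalkane-1,3-diones. Ring C is therefore not closed end to end: the six-membered ring C5–C6–C7–C9–C10–C4 is first annulated by the three-membered ring (cheletropic closure) and then merged with it, by cleavage of the shared bond, into the seven-membered ring. No stereocentre survives the step, since C7 and C9 of 28 become carbonyl carbons, so the face of carbenoid attack does not matter. Only chemoselectivity is needed: the enediol ether is the sole alkene and the most electron-rich site, FeCl3 cleaves the one cyclopropane bond flanked by both oxygen donors, and the C1 silyl ether is inert to both reagents.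

Step 19
Reactants: 29 7,9-dione (C1 OTBS)
Product: 30 (9R)-9-hydroxy-7-ketone
Conditions: (+)-Ipc2BCl [(+)-B-chlorodiisopinocampheylborane, from (−)-α-pinene] (1.5 equiv), THF, −25 °C → rt; then diethanolamine, Et2O
Reagents that add atoms: none
Why: Ipc2BCl reduces α-quaternary cycloalkanones by β-hydride transfer in a six-membered transition state in which the quaternary carbon is the large group, so the (+)-reagent gives the R carbinol; ring C is bisected by a local mirror plane that only the remote C1 and C3 substituents break, so the substrate has little facial bias and the reagent decides (sets C9).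

Step 20
Reactants: 30 (9R)-9-hydroxy-7-ketone
Product: 31 (7R,9R)-7,9-diol
Conditions: Me4NBH(OAc)3 (5 equiv), MeCN/AcOH 1:1, −30 °C
Reagents that add atoms: none
Why: Evans–Saksena reduction: the C9 hydroxyl exchanges onto boron and hydride is delivered intramolecularly to the C7 carbonyl on the face of the C9–O bond, so the new hydroxyl is trans to the first (sets C7 as R).

Step 21
Reactants: 31 (7R,9R)-7,9-diol; 32 angelic acid
Product: 34 7,9-diangelate (C1 OTBS), via angelic 2,4,6-trichlorobenzoic anhydride 33 (not isolated)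
Conditions: 32 (4 equiv), 2,4,6-trichlorobenzoyl chloride (4 equiv), Et3N, toluene, rt, 2 h; then 31, toluene, 80 °C
Reagents that add atoms: none
Why: Yamaguchi-type esterification through the mixed anhydride, the established way to make angelates without Z to E isomerisation; the alcohols attack the less hindered angeloyl carbonyl.

Step 22
Reactants: 34 7,9-diangelate (C1 OTBS)
Product: 35 7,9-diangelate C1 alcohol
Conditions: HF·pyridine, pyridine, THF, 0 °C → rt
Reagents that add atoms: none
Why: Fluoride-driven desilylation under buffered acidic conditions that neither hydrolyse nor isomerise the angelates.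

Step 23
Reactants: 35 7,9-diangelate C1 alcohol
Product: 36 7,9-diangeloyloxy-longipinan-1-one (target)
Conditions: Dess–Martin periodinane, CH2Cl2, rt
Reagents that add atoms: none
Why: Dess–Martin oxidation of the secondary alcohol to the C1 ketone; the only stereogenic α-carbon is the bridgehead C11, which cannot epimerise.

**Compound list**
1 | propargyl alcohol | C#CCO | starting material
2 | (E)-alkenylalane, dimethylaluminium alkoxide form (Al cis to CH3) | C[Al](C)/C=C(\C)CO[Al](C)C | intermediate
3 | (E)-3-iodo-2-methylprop-2-en-1-ol | I/C=C(\C)CO | intermediate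
4 | (E)-1-iodo-3-[(4-methoxybenzyl)oxy]-2-methylprop-1-ene | I/C=C(\C)COCc1ccc(OC)cc1 | intermediate
5 | methyl hydrogen (R)-3-methylglutarate, (3R)-5-methoxy-3-methyl-5-oxopentanoic acid | COC(=O)C[C@H](C)CC(=O)O | starting material
6 | methyl (3S)-5-chloro-3-methyl-5-oxopentanoate (acid chloride of 5; stereocentre unchanged, descriptor changes by priority) | COC(=O)C[C@H](C)CC(=O)Cl | intermediate
7 | (E)-alkenyllithium from 4 | [Li]/C=C(\C)COCc1ccc(OC)cc1 | intermediate
8 | (E)-alkenylzinc chloride | Cl[Zn]/C=C(\C)COCc1ccc(OC)cc1 | intermediate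
9 | methyl (3R,6E)-8-[(4-methoxybenzyl)oxy]-3,7-dimethyl-5-oxooct-6-enoate | COC(=O)C[C@H](C)CC(=O)/C=C(\C)COCc1ccc(OC)cc1 | intermediate
10 | methyl (3R,5S,6E)-5-hydroxy-8-[(4-methoxybenzyl)oxy]-3,7-dimethyloct-6-enoate | COC(=O)C[C@H](C)C[C@H](O)/C=C(\C)COCc1ccc(OC)cc1 | intermediate
11 | methyl (3R,5S,6E)-5-[(tert-butyldimethylsilyl)oxy]-8-[(4-methoxybenzyl)oxy]-3,7-dimethyloct-6-enoate | COC(=O)C[C@H](C)C[C@H](O[Si](C)(C)C(C)(C)C)/C=C(\C)COCc1ccc(OC)cc1 | intermediate
12 | (3R,5S,6E)-5-[(tert-butyldimethylsilyl)oxy]-8-[(4-methoxybenzyl)oxy]-3,7-dimethyloct-6-enoic acid | OC(=O)C[C@H](C)C[C@H](O[Si](C)(C)C(C)(C)C)/C=C(\C)COCc1ccc(OC)cc1 | intermediate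
13 | acid chloride of 12 | ClC(=O)C[C@H](C)C[C@H](O[Si](C)(C)C(C)(C)C)/C=C(\C)COCc1ccc(OC)cc1 | intermediate
14 | ketene from 13, (3R,5S,6E)-5-silyloxy-8-(4-methoxybenzyloxy)-3,7-dimethylocta-1,6-dien-1-one | O=C=C[C@H](C)C[C@H](O[Si](C)(C)C(C)(C)C)/C=C(\C)COCc1ccc(OC)cc1 | intermediate
15 | 2-[(tert-butyldimethylsilyl)oxy]-7-{[(4-methoxybenzyl)oxy]methyl}-4,7-dimethylbicyclo[3.1.1]heptan-6-one (C5 ketone; C1–OTBS and C3–CH3 cis, both on the C5 side of the bridge; C10–CH3 upper, CH2OPMB lower) | COc1ccc(COC[C@]2(C)[C@@H]3C(=O)[C@H]2[C@@H](O[Si](C)(C)C(C)(C)C)C[C@H]3C)cc1 | intermediate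
16 | C9 alcohol: as 15 with CH2OH on C10 | OC[C@]2(C)[C@@H]3C(=O)[C@H]2[C@@H](O[Si](C)(C)C(C)(C)C)C[C@H]3C | intermediate
17 | 2-bromo-2-methylpropanoyl bromide | CC(C)(Br)C(Br)=O | starting material
18 | 2-bromo-2-methylpropanoate of 16 | CC(C)(Br)C(=O)OC[C@]2(C)[C@@H]3C(=O)[C@H]2[C@@H](O[Si](C)(C)C(C)(C)C)C[C@H]3C | intermediate
19 | tricyclic hydroxy lactone: lactone ring C5–C6(CH3)2–C7(=O)–O–C9H2–C10 on the lower face, C5–OH upper | O=C1OC[C@]2(C)[C@@H]3[C@@](O)([C@H]2[C@@H](O[Si](C)(C)C(C)(C)C)C[C@H]3C)C1(C)C | intermediate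
20 | methyl oxalate of the C5 hydroxyl of 19 | O=C1OC[C@]2(C)[C@@H]3[C@@](OC(=O)C(=O)OC)([C@H]2[C@@H](O[Si](C)(C)C(C)(C)C)C[C@H]3C)C1(C)C | intermediate
21 | tricyclic lactone: as 19 with C5–H upper | O=C1OC[C@]2(C)[C@@H]3[C@@H]([C@H]2[C@@H](O[Si](C)(C)C(C)(C)C)C[C@H]3C)C1(C)C | intermediate
22 | diol: C10–CH2OH (C9) and C5–C(CH3)2–CH2OH (C6, C7), both lower | OC[C@]2(C)[C@@H]3[C@@H]([C@H]2[C@@H](O[Si](C)(C)C(C)(C)C)C[C@H]3C)C(C)(C)CO | intermediate
23 | dialdehyde (C7 and C9 formyl) | O=C[C@]2(C)[C@@H]3[C@@H]([C@H]2[C@@H](O[Si](C)(C)C(C)(C)C)C[C@H]3C)C(C)(C)C=O | intermediate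
24 | diacid (C7 and C9 carboxyl) | OC(=O)[C@]2(C)[C@@H]3[C@@H]([C@H]2[C@@H](O[Si](C)(C)C(C)(C)C)C[C@H]3C)C(C)(C)C(=O)O | intermediate
25 | dimethyl ester of 24 | COC(=O)[C@]2(C)[C@@H]3[C@@H]([C@H]2[C@@H](O[Si](C)(C)C(C)(C)C)C[C@H]3C)C(C)(C)C(=O)OC | intermediate
26 | tricyclic C7=C9 enediol bis(trimethylsilyl ether), C1 as OTBS (key-step precursor) | C[Si](C)(C)OC1=C(O[Si](C)(C)C)[C@]2(C)[C@@H]3[C@@H]([C@H]2[C@@H](O[Si](C)(C)C(C)(C)C)C[C@H]3C)C1(C)C | intermediate
27 | diiodomethane | ICI | starting material
28 | 7,9-bis(trimethylsilyloxy) cyclopropane C7–C8–C9 (CH2 on either face, not specified) | C[Si](C)(C)OC12CC1(O[Si](C)(C)C)[C@]3(C)[C@@H]4[C@@H]([C@H]3[C@@H](O[Si](C)(C)C(C)(C)C)C[C@H]4C)C2(C)C | intermediate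
29 | longipinane-7,9-dione, C1 as OTBS (key-step product) | O=C1CC(=O)[C@]2(C)[C@@H]3[C@@H]([C@H]2[C@@H](O[Si](C)(C)C(C)(C)C)C[C@H]3C)C1(C)C | intermediate
30 | (9R)-9-hydroxy-longipinan-7-one, C1 as OTBS | O=C1C[C@@H](O)[C@]2(C)[C@@H]3[C@@H]([C@H]2[C@@H](O[Si](C)(C)C(C)(C)C)C[C@H]3C)C1(C)C | intermediate
31 | (7R,9R)-longipinane-7,9-diol (trans), C1 as OTBS | O[C@@H]1C[C@@H](O)[C@]2(C)[C@@H]3[C@@H]([C@H]2[C@@H](O[Si](C)(C)C(C)(C)C)C[C@H]3C)C1(C)C | intermediate
32 | angelic acid, (Z)-2-methylbut-2-enoic acid | C/C=C(/C)C(=O)O | starting material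
33 | angelic 2,4,6-trichlorobenzoic anhydride | C/C=C(/C)C(=O)OC(=O)c1c(Cl)cc(Cl)cc1Cl | intermediate
34 | (7R,9R)-7,9-diangelate, C1 as OTBS | C/C=C(/C)C(=O)O[C@@H]1C[C@@H](OC(=O)/C(C)=C\C)[C@]2(C)[C@@H]3[C@@H]([C@H]2[C@@H](O[Si](C)(C)C(C)(C)C)C[C@H]3C)C1(C)C | intermediate
35 | (7R,9R)-7,9-diangelate, C1 alcohol | C/C=C(/C)C(=O)O[C@@H]1C[C@@H](OC(=O)/C(C)=C\C)[C@]2(C)[C@@H]3[C@@H]([C@H]2[C@@H](O)C[C@H]3C)C1(C)C | intermediate
36 | CNP0283599.1, (7R,9R)-7,9-diangeloyloxy-longipinan-1-one | C/C=C(/C)C(=O)O[C@@H]1C[C@@H](OC(=O)/C(C)=C\C)[C@]2(C)[C@@H]3[C@@H]([C@H]2C(=O)C[C@H]3C)C1(C)C | target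

**Step count**
Total: 23 steps. Longest linear sequence: 23 steps (1 → 36); 21 steps from 5.

**Steps most likely to fail**

Step 18 (key step). The zinc carbenoid may fail to reach the tetrasubstituted C7=C9 bond, which lies between two quaternary carbons, or zinc iodide may strip the silyl groups to the acyloin before methylene transfer. The fallback closes ring C by an intramolecular aldol addition, with C8 brought in as a methyl ketone carbon; it sets out from lactone 21 and returns at dione 29. MeLi (1.1 equiv, THF, −78 °C) should add once to the hindered lactone carbonyl to give the hydroxy methyl ketone F3. Dess–Martin oxidation gives the keto aldehyde F4, whose aldehyde cannot enolise and whose ketone enolises only at CH3. LiN(SiMe3)2 (THF, −78 °C) then closes the seven-membered ring by addition of C8 to C9, giving the hydroxy ketone F5 as a mixture of C9 epimers, and a second Dess–Martin oxidation gives 29.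

Step 7. The ketene may dimerise or polymerise faster than it adds to an alkene made less nucleophilic by two allylic oxygen substituents. The fallback is the keteniminium version of the cycloaddition; it sets out from ester 11 and returns at ketone 15. Aminolysis of 11 (Me2NH·HCl, Me3Al, toluene, 50 °C) should give the N,N-dimethylamide F1. Tf2O and 2,4,6-collidine in refluxing 1,2-dichloroethane convert it into the keteniminium ion, a much stronger electrophile, which should cyclise by the same crossed mode to the cyclobutaniminium triflate F2; hydrolysis (aq. NaHCO3, 60 °C) gives 15.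

Step 19. The chloroborane may be consumed by O-borylation of the enol form of the 1,3-dione, or it may not override the residual facial bias of the tricycle, so that carbinol epimers form. The fallback gives up reagent control; it sets out from 29 and returns at 31. LiAlH(Ot-Bu)3 (THF, −78 °C) should reduce the less hindered C9 carbonyl to the hydroxy ketone F5 as an epimer mixture. Hydroxyl-directed reduction as in step 20 converts it into two trans-diols, 31 and the (7S,9S)-diol F6, which are diastereomers and separable by chromatography. F6 is returned to 29 by double Dess–Martin oxidation and recycled.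

**Further compounds**
F1 | step 7 | N,N-dimethylamide of 12 | CN(C)C(=O)C[C@H](C)C[C@H](O[Si](C)(C)C(C)(C)C)/C=C(\C)COCc1ccc(OC)cc1
F2 | step 7 | cyclobutaniminium triflate (C5 as C=N+(CH3)2, otherwise as 15) | COc1ccc(COC[C@]2(C)[C@@H]3C(=[N+](C)C)[C@H]2[C@@H](O[Si](C)(C)C(C)(C)C)C[C@H]3C)cc1.[O-]S(=O)(=O)C(F)(F)F
F3 | step 18 | hydroxy methyl ketone (C9H2OH; C6–C7(=O)–C8H3) | OC[C@]2(C)[C@@H]3[C@@H]([C@H]2[C@@H](O[Si](C)(C)C(C)(C)C)C[C@H]3C)C(C)(C)C(C)=O
F4 | step 18 | keto aldehyde (C9 formyl; C7 methyl ketone) | O=C[C@]2(C)[C@@H]3[C@@H]([C@H]2[C@@H](O[Si](C)(C)C(C)(C)C)C[C@H]3C)C(C)(C)C(C)=O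
F5 | step 18 | 9-hydroxy-longipinan-7-one, C1 as OTBS, mixture of C9 epimers | O=C1CC(O)[C@]2(C)[C@@H]3[C@@H]([C@H]2[C@@H](O[Si](C)(C)C(C)(C)C)C[C@H]3C)C1(C)C
F6 | step 19 | (7S,9S)-longipinane-7,9-diol, C1 as OTBS | O[C@H]1C[C@H](O)[C@]2(C)[C@@H]3[C@@H]([C@H]2[C@@H](O[Si](C)(C)C(C)(C)C)C[C@H]3C)C1(C)C
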